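The cyclohexane is disconnected as a formal [3+3]. Ring numbering: C1 (CH bearing the side chain), C2, C3, C4 (C(CH3)Cl), C5 (CHBr), C6. C1/C5 are 1,3-related through C6 and C2/C4 through C3, so a linalool-derived enal (C5 aldehyde, C6=C1) and methyl 3-oxopentanoate (C2, temporary C3 ketone, C4 with the ring methyl) are united by an organocatalytic Michael/aldol-condensation domino that forms C1–C2 and C4=C5 in one operation and sets C1. The C3 oxygen is then removed by double allylic transposition; reagent-controlled epoxidation, bromide opening and a 1,2-bromine shift with chloride capture give the trans-diequatorial halides.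

Key step: step 4

Assumption: the D-fructose-derived Shi ketone is taken to epoxidise both trisubstituted alkenes (steps 1 and 10) with the facial sense of its standard trisubstituted substrates, giving an R-configured CH–O carbon.

Step 1
Reactants: 1 (R)-(−)-linalool
Product: 2 (3R)-5-[(2R)-3,3-dimethyloxiran-2-yl]-3-methylpent-1-en-3-ol
Conditions: 1,2:4,5-di-O-isopropylidene-D-erythro-2,3-hexodiulo-2,6-pyranose (D-fructose-derived Shi ketone, 0.3 equiv), Oxone (2KHSO5·KHSO4·K2SO4), K2CO3, Bu4NHSO4, MeCN/CH2(OMe)2/aq. Na2B4O7 buffer, 0 °C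
Reagents that add atoms: Oxone (potassium peroxymonosulfate), [K+].[O-]S(=O)(=O)OO
Why: Shi asymmetric epoxidation, in which the chiral dioxirane should oxidise only the electron-rich trisubstituted alkene (the vinyl group is inert) and set the new CH–O centre as R by reagent control through the spiro transition state.

Step 2
Reactants: 2 (3R)-5-[(2R)-3,3-dimethyloxiran-2-yl]-3-methylpent-1-en-3-ol; 3 (E)-but-2-enal (crotonaldehyde)
Product: 4 (2E,4R)-6-[(2R)-3,3-dimethyloxiran-2-yl]-4-hydroxy-4-methylhex-2-enal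
Conditions: crotonaldehyde (5 equiv), Hoveyda–Grubbs second-generation catalyst RuCl2(=CH-2-iPrOC6H4)(H2IMes) (5 mol%), CH2Cl2, 40 °C
Reagents that add atoms: none
Why: Olefin cross-metathesis of the hydroxyl-bearing vinyl group with excess enal should give the E-enal with loss of propene, and ring-closing metathesis cannot compete because the second alkene is already an epoxide.

Step 3
Reactants: 4 (2E,4R)-6-[(2R)-3,3-dimethyloxiran-2-yl]-4-hydroxy-4-methylhex-2-enal
Product: 5 (2E,4R)-6-[(2R)-3,3-dimethyloxiran-2-yl]-4-methyl-4-(triethylsilyloxy)hex-2-enal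
Conditions: Et3SiOTf, 2,6-lutidine, CH2Cl2, −78 °C
Reagents that add atoms: triethylsilyl trifluoromethanesulfonate, CC[Si](CC)(CC)OS(=O)(=O)C(F)(F)F
Why: Silyl triflate silylation of the tertiary alcohol should block lactol formation of the γ-hydroxy enal and later attack of this oxygen on ring electrophiles, without touching a stereocentre.

Step 4
Reactants: 5 (2E,4R)-6-[(2R)-3,3-dimethyloxiran-2-yl]-4-methyl-4-(triethylsilyloxy)hex-2-enal; 6 methyl 3-oxopentanoate
Product: 9 methyl (6R)-3-methyl-2-oxo-6-[(2R)-4-[(2R)-3,3-dimethyloxiran-2-yl]-2-(triethylsilyloxy)butan-2-yl]cyclohex-3-ene-1-carboxylate, via Michael adduct aldehyde 7 (not isolated), via cyclic aldol 8 (not isolated)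
Conditions: (S)-2-[diphenyl(trimethylsilyloxy)methyl]pyrrolidine (20 mol%), PhCO2H (20 mol%), toluene, 0 °C → rt; then 1,8-diazabicyclo[5.4.0]undec-7-ene (DBU), rt
Reagents that add atoms: none
Why: The amine converts enal 5 into an E-iminium ion, the doubly activated methylene of 6 adds to its β-carbon from the face not shielded by the diphenyl(silyloxy)methyl group (forming C1–C2; aldehyde 7 after enamine hydrolysis), and DBU then promotes intramolecular aldol addition of the propanoyl α-carbon to the aldehyde (8) and E1cB dehydration (forming C4=C5). The closest known reaction type is the organocatalytic Michael/aldol-condensation domino of β-keto esters with enals (formal [3+3], Robinson-type). The ring closes by a 6-(enolendo)-exo-trig aldol addition. The one stereocentre that is kept, C1, is set by the catalyst (Si-face attack in the sense known for (S)-diarylprolinol silyl ethers), which has to override the weak bias of the neighbouring quaternary silyloxy carbon. The step needs 1,4- rather than 1,2-addition, secured by iminium activation and the soft 1,3-dicarbonyl nucleophile, and aldol closure through the propanoyl carbon, secured because only this closure gives an unstrained six-membered ring and an irreversibly formed conjugated enone. The C3 ketone and the C2 ester are temporary activating groups removed in steps 5, 7 and 8.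

Step 5
Reactants: 9 methyl (6R)-3-methyl-2-oxo-6-[(2R)-4-[(2R)-3,3-dimethyloxiran-2-yl]-2-(triethylsilyloxy)butan-2-yl]cyclohex-3-ene-1-carboxylate
Product: 10 (5R)-5-[(2R)-4-[(2R)-3,3-dimethyloxiran-2-yl]-2-(triethylsilyloxy)butan-2-yl]-2-methylcyclohex-2-en-1-one
Conditions: LiOH, THF/H2O, 0 °C → rt; then AcOH to pH 5, 40 °C
Reagents that add atoms: none
Why: Saponification and decarboxylation of the resulting β-keto acid should leave the carvone-type enone, the ring stereocentre being β to the ketone and therefore not epimerisable.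

Step 6
Reactants: 10 (5R)-5-[(2R)-4-[(2R)-3,3-dimethyloxiran-2-yl]-2-(triethylsilyloxy)butan-2-yl]-2-methylcyclohex-2-en-1-one
Product: 11 (1R,4R,6R)-4-[(2R)-4-[(2R)-3,3-dimethyloxiran-2-yl]-2-(triethylsilyloxy)butan-2-yl]-1-methyl-7-oxabicyclo[4.1.0]heptan-2-one
Conditions: 30% aq. H2O2, NaOH (cat.), MeOH, 0 °C
Reagents that add atoms: hydrogen peroxide, OO
Why: Weitz–Scheffer nucleophilic epoxidation, in which hydroperoxide should add axially to the enone β-carbon anti to the pseudo-equatorial side chain (as with carvone), giving the epoxide trans to the side chain.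

Step 7
Reactants: 11 (1R,4R,6R)-4-[(2R)-4-[(2R)-3,3-dimethyloxiran-2-yl]-2-(triethylsilyloxy)butan-2-yl]-1-methyl-7-oxabicyclo[4.1.0]heptan-2-one
Product: 13 (1R,5S)-5-[(2R)-4-[(2R)-3,3-dimethyloxiran-2-yl]-2-(triethylsilyloxy)butan-2-yl]-2-methylcyclohex-2-en-1-ol (hydroxyl trans to the side chain), via epoxy hydrazone 12 (not isolated)
Conditions: N2H4·H2O, AcOH (cat.), MeOH, 0 °C → rt
Reagents that add atoms: none
Why: Wharton transposition, in which the epoxy hydrazone should fragment with loss of N2 to the allylic alcohol, so that the C3 oxygen is removed and the C–O configuration at C5 is retained.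

Step 8
Reactants: 13 (1R,5S)-5-[(2R)-4-[(2R)-3,3-dimethyloxiran-2-yl]-2-(triethylsilyloxy)butan-2-yl]-2-methylcyclohex-2-en-1-ol
Product: 15 triethyl{[(2R)-4-[(2R)-3,3-dimethyloxiran-2-yl]-2-[(1S)-4-methylcyclohex-3-en-1-yl]butan-2-yl]oxy}silane, via allylic sulfonylhydrazine 14 (not isolated)
Conditions: 2-nitrobenzenesulfonohydrazide, PPh3, diethyl azodicarboxylate, THF, −30 °C → rt
Reagents that add atoms: none
Why: Mitsunobu displacement by the sulfonyl hydrazide, sulfinate loss and retro-ene expulsion of N2 from the allylic diazene (reductive 1,3-transposition) should return the double bond to C4=C5 and place hydrogen on C3 without touching C1.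

Step 9
Reactants: 15 triethyl{[(2R)-4-[(2R)-3,3-dimethyloxiran-2-yl]-2-[(1S)-4-methylcyclohex-3-en-1-yl]butan-2-yl]oxy}silane
Product: 16 tert-butyldimethyl{[(3R,6R)-2-methyl-6-[(1S)-4-methylcyclohex-3-en-1-yl]-6-(triethylsilyloxy)hept-1-en-3-yl]oxy}silane
Conditions: t-BuMe2SiOTf, 2,6-lutidine, toluene, −78 °C → rt; then DBU, rt
Reagents that add atoms: tert-butyldimethylsilyl trifluoromethanesulfonate, CC(C)(C)[Si](C)(C)OS(=O)(=O)C(F)(F)F
Why: Silyl triflate-mediated isomerisation of the epoxide to an allylic silyl ether, in which ionisation at the tertiary epoxide carbon and loss of a methyl proton should give the isopropenyl carbinol ether with the R C–O centre retained.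

Step 10
Reactants: 16 tert-butyldimethyl{[(3R,6R)-2-methyl-6-[(1S)-4-methylcyclohex-3-en-1-yl]-6-(triethylsilyloxy)hept-1-en-3-yl]oxy}silane
Product: 17 (1S,4S,6R)-4-[(2R,5R)-5-(tert-butyldimethylsilyloxy)-6-methyl-2-(triethylsilyloxy)hept-6-en-2-yl]-1-methyl-7-oxabicyclo[4.1.0]heptane (epoxide oxygen trans to the side chain)
Conditions: 1,2:4,5-di-O-isopropylidene-D-erythro-2,3-hexodiulo-2,6-pyranose (0.3 equiv), Oxone (2KHSO5·KHSO4·K2SO4), K2CO3, Bu4NHSO4, MeCN/CH2(OMe)2/aq. Na2B4O7 buffer, 0 °C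
Reagents that add atoms: Oxone (potassium peroxymonosulfate), [K+].[O-]S(=O)(=O)OO
Why: Shi asymmetric epoxidation, in which reagent control should deliver oxygen to the ring-alkene face trans to the side chain (R CH–O carbon), while the 1,1-disubstituted alkene deactivated by its allylic silyloxy group reacts much more slowly.

Step 11
Reactants: 17 (1S,4S,6R)-4-[(2R,5R)-5-(tert-butyldimethylsilyloxy)-6-methyl-2-(triethylsilyloxy)hept-6-en-2-yl]-1-methyl-7-oxabicyclo[4.1.0]heptane
Product: 18 (1R,2R,5S)-2-bromo-5-[(2R,5R)-5-(tert-butyldimethylsilyloxy)-6-methyl-2-(triethylsilyloxy)hept-6-en-2-yl]-2-methylcyclohexan-1-ol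
Conditions: MgBr2·OEt2, Et2O, −40 → 0 °C
Reagents that add atoms: magnesium bromide diethyl etherate, [Mg+2].[Br-].[Br-].CCOCC
Why: Lewis acid-assisted epoxide opening, in which bromide should attack the tertiary carbon C4 with inversion in the mode where Markovnikov and trans-diaxial (Fürst–Plattner) preferences agree, giving axial C4–Br anti to the axial C5 hydroxyl.

Step 12
Reactants: 18 (1R,2R,5S)-2-bromo-5-[(2R,5R)-5-(tert-butyldimethylsilyloxy)-6-methyl-2-(triethylsilyloxy)hept-6-en-2-yl]-2-methylcyclohexan-1-ol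
Product: 20 tert-butyl{[(3R,6R)-6-[(1S,3S,4S)-3-bromo-4-chloro-4-methylcyclohexyl]-2-methyl-6-(triethylsilyloxy)hept-1-en-3-yl]oxy}dimethylsilane, via alkoxyphosphonium chloride 19 (not isolated)
Conditions: PPh3, N-chlorosuccinimide, CH2Cl2, −20 °C → rt
Reagents that add atoms: N-chlorosuccinimide, ClN1C(=O)CCC1=O
Why: Appel-type activation with neighbouring-group participation, in which the antiperiplanar C4 bromine should displace the oxyphosphonium group at C5 with inversion to a bromonium ion on the side-chain face, and chloride should open it at the tertiary carbon from the opposite face (net 1,2-bromine shift) to give the trans-diequatorial C5–Br/C4–Cl pair.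

Step 13
Reactants: 20 tert-butyl{[(3R,6R)-6-[(1S,3S,4S)-3-bromo-4-chloro-4-methylcyclohexyl]-2-methyl-6-(triethylsilyloxy)hept-1-en-3-yl]oxy}dimethylsilane
Product: 21 (3R,6R)-6-[(1S,3S,4S)-3-bromo-4-chloro-4-methylcyclohexyl]-2-methylhept-1-ene-3,6-diol
Conditions: HF·pyridine, pyridine/THF, 0 °C → rt
Reagents that add atoms: none
Why: Fluoride-mediated cleavage of both silyl ethers under non-basic conditions should free the diol without elimination or solvolysis of the halides.

Compound list
1 | (R)-(−)-linalool, (3R)-3,7-dimethylocta-1,6-dien-3-ol | CC(C)=CCC[C@@](C)(O)C=C | starting material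
2 | (3R)-5-[(2R)-3,3-dimethyloxiran-2-yl]-3-methylpent-1-en-3-ol | CC1(C)O[C@@H]1CC[C@@](C)(O)C=C | intermediate
3 | (E)-but-2-enal (crotonaldehyde) | C/C=C/C=O | starting material
4 | (2E,4R)-6-[(2R)-3,3-dimethyloxiran-2-yl]-4-hydroxy-4-methylhex-2-enal | CC1(C)O[C@@H]1CC[C@@](C)(O)/C=C/C=O | intermediate
5 | (2E,4R)-6-[(2R)-3,3-dimethyloxiran-2-yl]-4-methyl-4-(triethylsilyloxy)hex-2-enal | CC1(C)O[C@@H]1CC[C@@](C)(O[Si](CC)(CC)CC)/C=C/C=O | intermediate
6 | methyl 3-oxopentanoate | CCC(=O)CC(=O)OC | starting material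
7 | methyl (3R)-3-[(2R)-4-[(2R)-3,3-dimethyloxiran-2-yl]-2-(triethylsilyloxy)butan-2-yl]-5-oxo-2-propanoylpentanoate (C2 epimers; not isolated) | CC1(C)O[C@@H]1CC[C@@](C)(O[Si](CC)(CC)CC)[C@H](CC=O)C(C(=O)OC)C(=O)CC | intermediate
8 | methyl (6R)-4-hydroxy-3-methyl-2-oxo-6-[(2R)-4-[(2R)-3,3-dimethyloxiran-2-yl]-2-(triethylsilyloxy)butan-2-yl]cyclohexane-1-carboxylate (mixture at C1, C3, C4; not isolated) | CC1(C)O[C@@H]1CC[C@@](C)(O[Si](CC)(CC)CC)[C@H]2C(C(=O)OC)C(=O)C(C)C(O)C2 | intermediate
9 | methyl (6R)-3-methyl-2-oxo-6-[(2R)-4-[(2R)-3,3-dimethyloxiran-2-yl]-2-(triethylsilyloxy)butan-2-yl]cyclohex-3-ene-1-carboxylate (ester-bearing carbon not controlled) | CC1(C)O[C@@H]1CC[C@@](C)(O[Si](CC)(CC)CC)[C@H]2C(C(=O)OC)C(=O)C(C)=CC2 | intermediate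
10 | (5R)-5-[(2R)-4-[(2R)-3,3-dimethyloxiran-2-yl]-2-(triethylsilyloxy)butan-2-yl]-2-methylcyclohex-2-en-1-one | CC1(C)O[C@@H]1CC[C@@](C)(O[Si](CC)(CC)CC)[C@H]2CC(=O)C(C)=CC2 | intermediate
11 | (1R,4R,6R)-4-[(2R)-4-[(2R)-3,3-dimethyloxiran-2-yl]-2-(triethylsilyloxy)butan-2-yl]-1-methyl-7-oxabicyclo[4.1.0]heptan-2-one | CC1(C)O[C@@H]1CC[C@@](C)(O[Si](CC)(CC)CC)[C@H]2CC(=O)[C@]3(C)O[C@@H]3C2 | intermediate
12 | hydrazone of 11 (not isolated) | CC1(C)O[C@@H]1CC[C@@](C)(O[Si](CC)(CC)CC)[C@H]2CC(=NN)[C@]3(C)O[C@@H]3C2 | intermediate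
13 | (1R,5S)-5-[(2R)-4-[(2R)-3,3-dimethyloxiran-2-yl]-2-(triethylsilyloxy)butan-2-yl]-2-methylcyclohex-2-en-1-ol | CC1(C)O[C@@H]1CC[C@@](C)(O[Si](CC)(CC)CC)[C@H]2CC=C(C)[C@H](O)C2 | intermediate
14 | 1-[(1S,5S)-5-[(2R)-4-[(2R)-3,3-dimethyloxiran-2-yl]-2-(triethylsilyloxy)butan-2-yl]-2-methylcyclohex-2-en-1-yl]-1-(2-nitrophenylsulfonyl)hydrazine (not isolated) | CC1(C)O[C@@H]1CC[C@@](C)(O[Si](CC)(CC)CC)[C@H]2CC=C(C)[C@@H](N(N)S(=O)(=O)c3ccccc3[N+](=O)[O-])C2 | intermediate
15 | triethyl{[(2R)-4-[(2R)-3,3-dimethyloxiran-2-yl]-2-[(1S)-4-methylcyclohex-3-en-1-yl]butan-2-yl]oxy}silane | CC1(C)O[C@@H]1CC[C@@](C)(O[Si](CC)(CC)CC)[C@H]2CCC(C)=CC2 | intermediate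
16 | tert-butyldimethyl{[(3R,6R)-2-methyl-6-[(1S)-4-methylcyclohex-3-en-1-yl]-6-(triethylsilyloxy)hept-1-en-3-yl]oxy}silane | C=C(C)[C@H](O[Si](C)(C)C(C)(C)C)CC[C@@](C)(O[Si](CC)(CC)CC)[C@H]1CCC(C)=CC1 | intermediate
17 | (1S,4S,6R)-4-[(2R,5R)-5-(tert-butyldimethylsilyloxy)-6-methyl-2-(triethylsilyloxy)hept-6-en-2-yl]-1-methyl-7-oxabicyclo[4.1.0]heptane | C=C(C)[C@H](O[Si](C)(C)C(C)(C)C)CC[C@@](C)(O[Si](CC)(CC)CC)[C@H]1CC[C@]2(C)O[C@@H]2C1 | intermediate
18 | (1R,2R,5S)-2-bromo-5-[(2R,5R)-5-(tert-butyldimethylsilyloxy)-6-methyl-2-(triethylsilyloxy)hept-6-en-2-yl]-2-methylcyclohexan-1-ol | C=C(C)[C@H](O[Si](C)(C)C(C)(C)C)CC[C@@](C)(O[Si](CC)(CC)CC)[C@H]1CC[C@@](C)(Br)[C@H](O)C1 | intermediate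
19 | O-triphenylphosphonium chloride of 18 (not isolated) | C=C(C)[C@H](O[Si](C)(C)C(C)(C)C)CC[C@@](C)(O[Si](CC)(CC)CC)[C@H]1CC[C@@](C)(Br)[C@H](O[P+](c2ccccc2)(c2ccccc2)c2ccccc2)C1.[Cl-] | intermediate
20 | tert-butyl{[(3R,6R)-6-[(1S,3S,4S)-3-bromo-4-chloro-4-methylcyclohexyl]-2-methyl-6-(triethylsilyloxy)hept-1-en-3-yl]oxy}dimethylsilane | C=C(C)[C@H](O[Si](C)(C)C(C)(C)C)CC[C@@](C)(O[Si](CC)(CC)CC)[C@H]1CC[C@](C)(Cl)[C@@H](Br)C1 | intermediate
21 | (3R,6R)-6-[(1S,3S,4S)-3-bromo-4-chloro-4-methylcyclohexyl]-2-methylhept-1-ene-3,6-diol | C=C(C)[C@H](O)CC[C@@](C)(O)[C@H]1CC[C@](C)(Cl)[C@@H](Br)C1 | target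

Total step count: 13. Longest linear sequence: 13 steps (1 → 21).

Steps most likely to fail

Step 4. The conjugate addition may stall or lose facial control, because the β-carbon of 5 is flanked by a fully substituted silyloxy carbon; racemic background addition or 1,2-addition would then erode the configuration at C1. The fallback sets out from 6 and returns at 10, forming the same two bonds by a stereospecific dianion annulation. 6-Methylhept-5-en-2-one and c-C3H5MgBr should give 2-cyclopropyl-6-methylhept-5-en-2-ol F1. Aqueous HBr should open it by the Julia cyclopropylcarbinyl rearrangement to (3E)-1-bromo-4,8-dimethylnona-3,7-diene F2. Shi epoxidation of both trisubstituted alkenes with the same ketone should give (2R,3R)-3-(2-bromoethyl)-2-{2-[(2R)-3,3-dimethyloxiran-2-yl]ethyl}-2-methyloxirane F3. The dianion of 6 (NaH, then n-BuLi, THF, 0 °C) should be alkylated at its γ-carbon by the bromide to give methyl 4-methyl-3-oxo-6-[(2R,3R)-3-{2-[(2R)-3,3-dimethyloxiran-2-yl]ethyl}-3-methyloxiran-2-yl]hexanoate F4. On warming, the remaining β-keto ester enolate of F4 should open the nearer epoxide at its CH carbon with inversion (6-(enolendo)-exo-tet), and the released tertiary alkoxide should lactonise to the bicyclic keto lactone F5. LiOH followed by AcOH (hydrolysis and decarboxylation) should give the hydroxy ketone F6. Et3SiOTf should give the silyl ether F7. Me3SiOTf/Et3N should give the more substituted trimethylsilyl enol ether F8, and Pd(OAc)2 (Saegusa–Ito oxidation) should then give 10.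

Step 12. Chloride may capture the bromonium ion at the secondary carbon C5 (the trans-diaxial mode) instead of the tertiary carbon C4, or elimination may intervene. The fallback sets out from 18 and returns at 20. The same activation would then deliver the diaxial regioisomer with chlorine at C5 and bromine at C4, F11. Heating F11 in a polar solvent (MeCN, catalytic Bu4NCl, 60 °C) should equilibrate it through the same bromonium/chloride ion pair to the diequatorial isomer 20 (diaxial-to-diequatorial rearrangement of a vicinal dihalide, which interchanges the two halogens). 20 would be separated and F11 recycled.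

Step 10. The reagent may fail to override the substrate, giving both epoxide faces, or may also attack the isopropenyl alkene. The fallback sets out from 16 and returns at 17. Epoxidation with one equivalent of m-chloroperbenzoic acid should give 17 together with its diastereomer with oxygen cis to the side chain, F9. Pyrrolidine in water should then consume only F9, by trans-diaxial aminolysis at its CH carbon, to give the amino alcohol F10. 17 should be left unchanged, because its diaxial opening would require attack at the tertiary carbon, and is recovered by chromatography.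

Further compounds
F1 | step 4 | 2-cyclopropyl-6-methylhept-5-en-2-ol | CC(C)=CCCC(C)(O)C1CC1
F2 | step 4 | (3E)-1-bromo-4,8-dimethylnona-3,7-diene | CC(C)=CCC/C(C)=C/CCBr
F3 | step 4 | (2R,3R)-3-(2-bromoethyl)-2-{2-[(2R)-3,3-dimethyloxiran-2-yl]ethyl}-2-methyloxirane | CC1(C)O[C@@H]1CC[C@@]2(C)O[C@@H]2CCBr
F4 | step 4 | methyl 4-methyl-3-oxo-6-[(2R,3R)-3-{2-[(2R)-3,3-dimethyloxiran-2-yl]ethyl}-3-methyloxiran-2-yl]hexanoate | CC1(C)O[C@@H]1CC[C@@]2(C)O[C@@H]2CCC(C)C(=O)CC(=O)OC
F5 | step 4 | bicyclic keto lactone: 3-{2-[(2R)-3,3-dimethyloxiran-2-yl]ethyl}-3,6-dimethylhexahydro-2-benzofuran-1,7-dione, (3R,3aR) | CC1(C)O[C@@H]1CC[C@@]2(C)OC(=O)C3C(=O)C(C)CC[C@@H]23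
F6 | step 4 | (5R)-5-[(2R)-4-[(2R)-3,3-dimethyloxiran-2-yl]-2-hydroxybutan-2-yl]-2-methylcyclohexan-1-one (C2 epimers) | CC1(C)O[C@@H]1CC[C@@](C)(O)[C@H]2CC(=O)C(C)CC2
F7 | step 4 | triethylsilyl ether of F6 | CC1(C)O[C@@H]1CC[C@@](C)(O[Si](CC)(CC)CC)[C@H]2CC(=O)C(C)CC2
F8 | step 4 | trimethylsilyl enol ether of F7 (more substituted enol) | CC1(C)O[C@@H]1CC[C@@](C)(O[Si](CC)(CC)CC)[C@H]2CC(O[Si](C)(C)C)=C(C)CC2
F9 | step 10 | diastereomer of 17 with the epoxide oxygen cis to the side chain, (1R,4S,6S) | C=C(C)[C@H](O[Si](C)(C)C(C)(C)C)CC[C@@](C)(O[Si](CC)(CC)CC)[C@H]1CC[C@@]2(C)O[C@H]2C1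
F10 | step 10 | (1R,2R,4S)-4-[(2R,5R)-5-(tert-butyldimethylsilyloxy)-6-methyl-2-(triethylsilyloxy)hept-6-en-2-yl]-1-methyl-2-(pyrrolidin-1-yl)cyclohexan-1-ol | C=C(C)[C@H](O[Si](C)(C)C(C)(C)C)CC[C@@](C)(O[Si](CC)(CC)CC)[C@H]1CC[C@@](C)(O)[C@H](N2CCCC2)C1
F11 | step 12 | diaxial regioisomer of 20 with chlorine at C5 and bromine at C4 | C=C(C)[C@H](O[Si](C)(C)C(C)(C)C)CC[C@@](C)(O[Si](CC)(CC)CC)[C@H]1CC[C@@](C)(Br)[C@H](Cl)C1
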